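The C5–O1 bond of the γ-lactone is the disconnection (ring atoms O1, C2, C3, C4, C5; side chain C1′ to C10′ on C3). The isobutenyl group on C5 ends in two identical methyl groups, so a π-allylpalladium unit over C5 and the isobutenyl carbons can change faces. One zerovalent-palladium step therefore closes the five-membered ring and sets C5 trans to the C4 silyloxy group, with no C5 stereocentre made beforehand. The precursor, acid 20, is open-chain: a C2 carboxylic acid on the (E)-C3=C1′ alkene, TBS ethers at C4 and C3′, a TBDPS ether at C10′ and an (E)-tertiary allylic methyl carbonate. It comes from a nerol-derived alkyne and a hydroxy enal.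

Key step: step 12

Remark on the chemistry: the facial sense of the two catalyst-controlled additions (Re face with (R)-TRIP in step 3, Si face with (S,S)-ProPhenol in step 7) is assumed from the usual models for these catalysts; each would be checked by Mosher ester analysis and the mirror-image catalyst used if the sense were opposite.

Numbering used in the names: lactone O1, C2(=O), C3, C4, C5; C6 (=CH) and C7 (CMe2) are the isobutenyl carbons; side chain C1′ (=CH on C3) to C10′ (CH2O). The C4 descriptor is R in the open-chain compounds and S in the lactones only because the CIP priorities change on ring closure.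

Step 1
Reactants: 1 nerol
Product: 2 neryl tert-butyldiphenylsilyl ether
Conditions: TBDPSCl, imidazole, CH2Cl2, 0 °C to rt
Reagents that add atoms: tert-butyldiphenylsilyl chloride CC(C)(C)[Si](Cl)(c1ccccc1)c1ccccc1
Why: Imidazole-promoted silylation of a primary allylic alcohol gives a robust silyl ether, chosen because an allylic ester at C10′ would ionise in step 12.

Step 2
Reactants: 2 neryl tert-butyldiphenylsilyl ether
Product: 4 (2E,6Z)-8-(tert-butyldiphenylsilyloxy)-2,6-dimethylocta-2,6-dienal, via allylic alcohol 3 (not isolated)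
Conditions: SeO2 (0.3 equiv), t-BuOOH, salicylic acid (cat.), CH2Cl2, rt; crude, then MnO2, CH2Cl2, rt
Reagents that add atoms: selenium dioxide O=[Se]=O (oxygen donor, regenerated by tert-butyl hydroperoxide CC(C)(C)OO)
Why: Riley allylic oxidation (ene reaction then [2,3]-sigmatropic shift) attacks the E-methyl group of the electron-richer remote trisubstituted alkene, which fixes the (E)-C4′=C5′ geometry, and MnO2 then oxidises the allylic alcohol so that alcohol and any aldehyde already formed converge on 4.

Step 3
Reactants: 4 (2E,6Z)-8-(tert-butyldiphenylsilyloxy)-2,6-dimethylocta-2,6-dienal; 5 allenylboronic acid pinacol ester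
Product: 7 (4R,5E,9Z)-11-(tert-butyldiphenylsilyloxy)-5,9-dimethylundeca-5,9-dien-1-yn-4-ol, via borate ester 6 (not isolated)
Conditions: (R)-TRIP phosphoric acid (10 mol %), 4 Å molecular sieves, toluene, −20 to 0 °C; aqueous work-up
Reagents that add atoms: none
Why: Chiral phosphoric acid-catalysed propargylation of an aldehyde with an allenylboronate passes through a closed six-membered SE2′ transition state that gives only the homopropargylic skeleton, and the (R)-TRIP pocket should direct addition to the Re face of the enal, setting C3′ as R, before the borate ester hydrolyses on work-up.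

Step 4
Reactants: 7 (4R,5E,9Z)-11-(tert-butyldiphenylsilyloxy)-5,9-dimethylundeca-5,9-dien-1-yn-4-ol
Product: 8 (4R,5E,9Z)-4-(tert-butyldimethylsilyloxy)-11-(tert-butyldiphenylsilyloxy)-5,9-dimethylundeca-5,9-dien-1-yne (fragment A)
Conditions: TBSCl, imidazole, DMF, rt
Reagents that add atoms: tert-butyldimethylsilyl chloride CC(C)(C)[Si](C)(C)Cl
Why: Silylation caps the secondary allylic alcohol as an ether that neither quenches the zinc reagent of step 7 nor ionises under zerovalent palladium.

Step 5
Reactants: 9 2-methylbut-3-en-2-ol; 10 (E)-but-2-enal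
Product: 11 (E)-4-hydroxy-4-methylpent-2-enal
Conditions: second-generation Hoveyda–Grubbs catalyst RuCl2(SIMes)(=CH–C6H4-2-OiPr) (2.5 mol %), 10 (5 equiv), CH2Cl2, 40 °C
Reagents that add atoms: none
Why: Olefin cross-metathesis between a slowly homodimerising tertiary allylic alcohol and excess crotonaldehyde should give the thermodynamically preferred E enal with loss of propene.

Step 6
Reactants: 11 (E)-4-hydroxy-4-methylpent-2-enal
Product: 12 (E)-4-methyl-4-(trimethylsilyloxy)pent-2-enal (fragment B)
Conditions: TMSCl, imidazole, DMF, 0 °C to rt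
Reagents that add atoms: trimethylsilyl chloride C[Si](C)(C)Cl
Why: Imidazole-promoted silylation masks the only protic group of the electrophile for the zinc chemistry of step 7 as an ether that mild methanolysis removes afterwards.

Step 7
Reactants: 8 fragment A alkyne; 12 (E)-4-methyl-4-(trimethylsilyloxy)pent-2-enal
Product: 14 (3′R,4R)-enynediol (C1′≡C3 alkyne; C4 secondary OH; (E)-C5=C6; C7 tertiary OH; C3′ OTBS; C10′ OTBDPS), via trimethylsilyl ether 13 (not isolated)
Conditions: (S,S)-ProPhenol (20 mol %), Ph3P=O (40 mol %), Me2Zn (3 equiv), 12 (1.5 equiv), toluene, 0–4 °C; aq NH4Cl; then K2CO3, MeOH, rt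
Reagents that add atoms: none
Why: Zinc–ProPhenol-catalysed asymmetric alkynylation of an α,β-unsaturated aldehyde transfers the alkynyl group from the dinuclear zinc alkynylide to the Si face of the enal under ligand control, setting C4 as R independently of the remote C3′ centre, and K2CO3 in methanol then cleaves only the tertiary trimethylsilyl ether.

Step 8
Reactants: 14 (3′R,4R)-enynediol
Product: 16 (3′R,4R)-(E)-C3-iodoalkene diol (iodine on C3 cis to H on C1′), via alkenylstannane 15 (not isolated)
Conditions: Bu3SnH (1.3 equiv, slow addition), PdCl2(PPh3)2 (5 mol %), THF, 0 °C to rt; then I2, CH2Cl2, 0 °C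
Reagents that add atoms: tributyltin hydride CCCC[SnH](CCCC)CCCC (tin stays only in 15); iodine II
Why: Palladium-catalysed hydrostannation adds H and Sn syn across the alkyne with tin at C3, the carbon next to the free carbinol (inductive and coordinating effect of the propargylic oxygen), and iododestannylation proceeds with retention, so H on C1′ and iodine on C3 end up cis as the E alkylidene of the target requires.

Step 9
Reactants: 16 (3′R,4R)-(E)-C3-iodoalkene diol
Product: 17 C4 tert-butyldimethylsilyl ether of 16 (C7 tertiary OH free)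
Conditions: TBSCl (1.3 equiv), imidazole, DMF, rt
Reagents that add atoms: tert-butyldimethylsilyl chloride CC(C)(C)[Si](C)(C)Cl
Why: Silylation with TBSCl and imidazole distinguishes the secondary allylic alcohol from the tertiary one on steric grounds, and the C4 silyl ether blocks β-lactone formation in step 10 and later directs the ring closure.

Step 10
Reactants: 17 C4 tert-butyldimethylsilyl ether of 16
Product: 18 (3′R,4R)-(E)-C2 carboxylic acid with free C7 tertiary alcohol
Conditions: PdCl2(PPh3)2 (5 mol %), CO (1 atm), Et3N, DMF–H2O (5:1), 50 °C; work-up at pH 4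
Reagents that add atoms: carbon monoxide [C-]#[O+]; water O
Why: Palladium-catalysed hydroxycarbonylation of an alkenyl iodide (oxidative addition, CO insertion, hydrolysis of the acylpalladium species) installs C2 with retention of alkene geometry, while silyl ethers and the free tertiary allylic alcohol are not ionised by zerovalent palladium and acyl capture by the tertiary oxygen would need a seven-membered ring holding an E alkene.

Step 11
Reactants: 18 (3′R,4R)-(E)-C2 carboxylic acid with free C7 tertiary alcohol
Product: 20 (3′R,4R)-(E)-C2 carboxylic acid bearing C4 OTBS and the (E)-tertiary allylic methyl carbonate at C7, via mixed anhydride 19 (not isolated)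
Conditions: LiN(SiMe3)2 (2.2 equiv), THF, −78 °C; ClCO2Me (2.5 equiv), −78 to 0 °C; then pyridine–H2O, rt; work-up at pH 5
Reagents that add atoms: methyl chloroformate COC(=O)Cl
Why: O-Acylation of the lithium alkoxide with the chloroformate gives the tertiary carbonate, while the carboxylate is converted at the same time into a mixed carboxylic–carbonic anhydride that water and pyridine hydrolyse back to the acid whichever carbonyl is attacked, the hindered tertiary carbonate being far less electrophilic.

Step 12
Reactants: 20 (3′R,4R)-(E)-C2 carboxylic acid bearing C4 OTBS and the (E)-tertiary allylic methyl carbonate at C7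
Product: 21 (3′R,4S,5R)-tris-silyl lactone (4,5-trans; isobutenyl on C5; (E)-C3=C1′)
Conditions: Pd2(dba)3·CHCl3 (2.5 mol %), PPh3 (20 mol %), THF (0.02 M), rt to 40 °C
Reagents that add atoms: none
Why: Zerovalent palladium ionises the tertiary allylic carbonate with loss of CO2 and methoxide, which deprotonates the acid, and the carboxylate attacks the C5 terminus of the π-allyl complex anti to the metal (Tsuji–Trost allylic substitution; the closest known type is the cyclisation of carboxylic acids onto allylic carbonates to give γ-alkenyl-γ-butyrolactones). The O1–C5 bond closes the five-membered lactone ring in a 5-exo mode, whereas attack at the dimethyl terminus would need a seven-membered ring. The new C5 stereocentre is controlled by the existing C4 centre: the two diastereomeric π-allyl complexes interconvert by η3–η1–η3 slippage at the terminus carrying two equal methyl groups, and the lactone, itself an allylic ester, can re-ionise, so the ring should settle with isobutenyl trans to the silyloxy group. The step needs 4,5-trans selectivity and ionisation at one site only; the bulky C4 silyloxy group next to C5 should secure the first, and carrying the oxygens at C3′, C4 and C10′ as silyl ethers, which zerovalent palladium does not ionise, secures the second. The E geometry of C3=C1′ lies outside the allyl unit and is untouched.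

Step 13
Reactants: 21 (3′R,4S,5R)-tris-silyl lactone
Product: 22 (3′R,4S,5R)-triol lactone (OH at C4, C3′ and C10′)
Conditions: TBAF, AcOH (1:1, 6 equiv), THF, 0 °C to rt
Reagents that add atoms: none
Why: Fluoride-mediated desilylation removes all three silyl ethers, buffered with acetic acid so that the alkylidene lactone and the allylic C5–O1 bond do not meet free alkoxide, and the E alkene keeps the C3′ hydroxyl away from the lactone carbonyl.

Step 14
Reactants: 22 (3′R,4S,5R)-triol lactone
Product: 23 (3′R,4S,5R)-C10′ benzoate diol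
Conditions: BzCl (1.05 equiv), 2,4,6-collidine, CH2Cl2, −78 to −40 °C
Reagents that add atoms: benzoyl chloride O=C(Cl)c1ccccc1
Why: Acylation under kinetic control with a hindered pyridine base at low temperature should select the unhindered primary allylic C10′ hydroxyl over the two secondary ones.

Step 15
Reactants: 23 (3′R,4S,5R)-C10′ benzoate diol
Product: 24 target CNP0262857.1
Conditions: Ac2O, pyridine, DMAP (5 mol %), CH2Cl2, 0 °C
Reagents that add atoms: acetic anhydride CC(=O)OC(C)=O
Why: DMAP-catalysed acetylation esterifies the two remaining secondary hydroxyls at C3′ and C4 without breaking any C–O bond, so no stereocentre is touched.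

Compound list
1 | nerol | CC(C)=CCC/C(C)=C\CO | starting material
2 | neryl tert-butyldiphenylsilyl ether | CC(C)=CCC/C(C)=C\CO[Si](c1ccccc1)(c1ccccc1)C(C)(C)C | intermediate
3 | (2E,6Z)-8-(tert-butyldiphenylsilyloxy)-2,6-dimethylocta-2,6-dien-1-ol | OC/C(C)=C/CC/C(C)=C\CO[Si](c1ccccc1)(c1ccccc1)C(C)(C)C | intermediate
4 | (2E,6Z)-8-(tert-butyldiphenylsilyloxy)-2,6-dimethylocta-2,6-dienal | O=C/C(C)=C/CC/C(C)=C\CO[Si](c1ccccc1)(c1ccccc1)C(C)(C)C | intermediate
5 | allenylboronic acid pinacol ester | C=C=CB1OC(C)(C)C(C)(C)O1 | starting material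
6 | pinacol borate ester of alcohol 7 | CC1(C)OB(O[C@H](CC#C)/C(C)=C/CC/C(C)=C\CO[Si](c2ccccc2)(c2ccccc2)C(C)(C)C)OC1(C)C | intermediate
7 | (4R,5E,9Z)-11-(tert-butyldiphenylsilyloxy)-5,9-dimethylundeca-5,9-dien-1-yn-4-ol | O[C@H](CC#C)/C(C)=C/CC/C(C)=C\CO[Si](c1ccccc1)(c1ccccc1)C(C)(C)C | intermediate
8 | (4R,5E,9Z)-4-(tert-butyldimethylsilyloxy)-11-(tert-butyldiphenylsilyloxy)-5,9-dimethylundeca-5,9-dien-1-yne (fragment A) | CC(C)(C)[Si](C)(C)O[C@H](CC#C)/C(C)=C/CC/C(C)=C\CO[Si](c1ccccc1)(c1ccccc1)C(C)(C)C | intermediate
9 | 2-methylbut-3-en-2-ol | CC(C)(O)C=C | starting material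
10 | (E)-but-2-enal (crotonaldehyde) | C/C=C/C=O | starting material
11 | (E)-4-hydroxy-4-methylpent-2-enal | CC(C)(O)/C=C/C=O | intermediate
12 | (E)-4-methyl-4-(trimethylsilyloxy)pent-2-enal (fragment B) | CC(C)(O[Si](C)(C)C)/C=C/C=O | intermediate
13 | (3′R,4R)-propargylic alcohol with C7 trimethylsilyl ether | CC(C)(C)[Si](C)(C)O[C@H](CC#C[C@H](O)/C=C/C(C)(C)O[Si](C)(C)C)/C(C)=C/CC/C(C)=C\CO[Si](c1ccccc1)(c1ccccc1)C(C)(C)C | intermediate
14 | (3′R,4R)-enynediol | CC(C)(C)[Si](C)(C)O[C@H](CC#C[C@H](O)/C=C/C(C)(C)O)/C(C)=C/CC/C(C)=C\CO[Si](c1ccccc1)(c1ccccc1)C(C)(C)C | intermediate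
15 | (3′R,4R)-(E)-C3-tributylstannyl alkene diol | CC(C)(C)[Si](C)(C)O[C@H](C/C=C(/[Sn](CCCC)(CCCC)CCCC)[C@H](O)/C=C/C(C)(C)O)/C(C)=C/CC/C(C)=C\CO[Si](c1ccccc1)(c1ccccc1)C(C)(C)C | intermediate
16 | (3′R,4R)-(E)-C3-iodoalkene diol | CC(C)(C)[Si](C)(C)O[C@H](C/C=C(/I)[C@H](O)/C=C/C(C)(C)O)/C(C)=C/CC/C(C)=C\CO[Si](c1ccccc1)(c1ccccc1)C(C)(C)C | intermediate
17 | C4 tert-butyldimethylsilyl ether of 16 | CC(C)(C)[Si](C)(C)O[C@H](C/C=C(/I)[C@H](O[Si](C)(C)C(C)(C)C)/C=C/C(C)(C)O)/C(C)=C/CC/C(C)=C\CO[Si](c1ccccc1)(c1ccccc1)C(C)(C)C | intermediate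
18 | (3′R,4R)-(E)-C2 acid with free C7 tertiary alcohol | CC(C)(C)[Si](C)(C)O[C@H](C/C=C(/C(=O)O)[C@H](O[Si](C)(C)C(C)(C)C)/C=C/C(C)(C)O)/C(C)=C/CC/C(C)=C\CO[Si](c1ccccc1)(c1ccccc1)C(C)(C)C | intermediate
19 | mixed carboxylic–carbonic anhydride of 20 | CC(C)(C)[Si](C)(C)O[C@H](C/C=C(/C(=O)OC(=O)OC)[C@H](O[Si](C)(C)C(C)(C)C)/C=C/C(C)(C)OC(=O)OC)/C(C)=C/CC/C(C)=C\CO[Si](c1ccccc1)(c1ccccc1)C(C)(C)C | intermediate
20 | (3′R,4R)-(E)-C2 acid with C4 OTBS and (E)-tertiary allylic methyl carbonate (key-step precursor) | CC(C)(C)[Si](C)(C)O[C@H](C/C=C(/C(=O)O)[C@H](O[Si](C)(C)C(C)(C)C)/C=C/C(C)(C)OC(=O)OC)/C(C)=C/CC/C(C)=C\CO[Si](c1ccccc1)(c1ccccc1)C(C)(C)C | intermediate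
21 | (3′R,4S,5R)-tris-silyl lactone (key-step product) | CC(C)(C)[Si](C)(C)O[C@H](C/C=C1/C(=O)O[C@H](C=C(C)C)[C@H]1O[Si](C)(C)C(C)(C)C)/C(C)=C/CC/C(C)=C\CO[Si](c1ccccc1)(c1ccccc1)C(C)(C)C | intermediate
22 | (3′R,4S,5R)-triol lactone | O[C@H](C/C=C1/C(=O)O[C@H](C=C(C)C)[C@H]1O)/C(C)=C/CC/C(C)=C\CO | intermediate
23 | (3′R,4S,5R)-C10′ benzoate diol | O[C@H](C/C=C1/C(=O)O[C@H](C=C(C)C)[C@H]1O)/C(C)=C/CC/C(C)=C\COC(=O)c1ccccc1 | intermediate
24 | CNP0262857.1, (3′R,4S,5R)-C3′,C4-diacetate C10′-benzoate | CC(=O)O[C@H](C/C=C1/C(=O)O[C@H](C=C(C)C)[C@H]1OC(C)=O)/C(C)=C/CC/C(C)=C\COC(=O)c1ccccc1 | target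

Total step count: 15. Longest linear sequence: 13 steps (steps 1–4 and 7–15); steps 5 and 6 make fragment B in parallel.

Steps most likely to fail

1. Step 12. Facial selection at C5 may be incomplete if the closure stops under kinetic control before the π-allyl diastereomers or the lactone epimers have equilibrated. β-Hydride loss from the allyl complex to a diene is a second drain. The fallback sets C5 by a stereospecific SN2 inversion instead of by equilibration. It sets out from 20: the closure is run as before and the (3′R,4S,5S)-4,5-cis lactone F1 is separated. F1 is opened with LiOH in THF–H2O at 0 °C to the (3′R,4S,5S)-C5-hydroxy acid F2, which is acidified cold to pH 5 and used at once. Mitsunobu lactonisation of F2 (PPh3, DIAD, THF, 0 °C) closes the ring with inversion at C5 and returns to 21.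

2. Step 8. Tin may be delivered to C1′ instead of C3, and the alkenylstannane may be protodestannylated before iodination. The fallback replaces catalyst-controlled hydrostannation by alkoxide-directed, titanocene-catalysed hydromagnesiation. It sets out from 14: i-BuMgCl (3.5 equiv) and Cp2TiCl2 (10 mol %) in Et2O at rt should add H and Mg syn, with the metal held at C3 next to the magnesium alkoxide, to give the C3-chloromagnesio alkene bis(chloromagnesium alkoxide) F3. Iodine at −78 °C then gives the iodide with retention, and the route is rejoined at 16.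

3. Step 11. Acylation may occur at the carboxylate in competition with the hindered alkoxide, and the mixed anhydride may collapse to a methyl ester by decarboxylation. The fallback keeps C2 as an ester while the carbonate is made. It sets out from 17: carbonylation with PdCl2(PPh3)2, CO (1 atm), 2-(trimethylsilyl)ethanol and Et3N in DMF at 60 °C gives the 2-(trimethylsilyl)ethyl ester with free C7 alcohol F4. LiN(SiMe3)2 and ClCO2Me in THF at −78 °C then give the 2-(trimethylsilyl)ethyl ester methyl carbonate F5. Brief treatment of F5 with tris(dimethylamino)sulfonium difluorotrimethylsilicate in DMF at 0 °C fragments the ester faster than it attacks the hindered silyl ethers and returns to 20.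

Further compounds
F1 | step 12 | (3′R,4S,5S)-4,5-cis tris-silyl lactone (C5 epimer of 21) | CC(C)(C)[Si](C)(C)O[C@H](C/C=C1/C(=O)O[C@@H](C=C(C)C)[C@H]1O[Si](C)(C)C(C)(C)C)/C(C)=C/CC/C(C)=C\CO[Si](c1ccccc1)(c1ccccc1)C(C)(C)C
F2 | step 12 | (3′R,4S,5S)-C5-hydroxy acid from F1 | CC(C)(C)[Si](C)(C)O[C@H](C/C=C(/C(=O)O)[C@H](O[Si](C)(C)C(C)(C)C)[C@@H](O)C=C(C)C)/C(C)=C/CC/C(C)=C\CO[Si](c1ccccc1)(c1ccccc1)C(C)(C)C
F3 | step 8 | C3-chloromagnesio alkene bis(chloromagnesium alkoxide) | CC(C)(C)[Si](C)(C)O[C@H](C/C=C(/[Mg]Cl)[C@H](O[Mg]Cl)/C=C/C(C)(C)O[Mg]Cl)/C(C)=C/CC/C(C)=C\CO[Si](c1ccccc1)(c1ccccc1)C(C)(C)C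
F4 | step 11 | 2-(trimethylsilyl)ethyl ester of 18 | CC(C)(C)[Si](C)(C)O[C@H](C/C=C(/C(=O)OCC[Si](C)(C)C)[C@H](O[Si](C)(C)C(C)(C)C)/C=C/C(C)(C)O)/C(C)=C/CC/C(C)=C\CO[Si](c1ccccc1)(c1ccccc1)C(C)(C)C
F5 | step 11 | 2-(trimethylsilyl)ethyl ester of 20 | CC(C)(C)[Si](C)(C)O[C@H](C/C=C(/C(=O)OCC[Si](C)(C)C)[C@H](O[Si](C)(C)C(C)(C)C)/C=C/C(C)(C)OC(=O)OC)/C(C)=C/CC/C(C)=C\CO[Si](c1ccccc1)(c1ccccc1)C(C)(C)C
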